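## Retrosynthetic overview

- Target ⇐ its O-benzyl ether by a final hydrogenolysis. Both benzene rings are bought, so the γ-lactone is the only ring made, and it is closed in the penultimate step.
- Lactone ⇐ acyclic iodomethyl (2R,3E)-2-benzyl-4-arylbut-3-enoate. The C4–C5 bond is closed by 5-exo-trig attack of an acyloxymethyl radical (C5) on C4 of a C4=C7 styrene. This is a radical union of two acceptor-type carbons: the oxygen-bound C5 and C4, which lies β to the carbonyl.
- Enabling feature: C5 sits on the ester oxygen O1, so O1–C2(=O)–C3 is a ready-made three-atom tether from C5 to C4. The 3,4,5-trimethoxyphenyl ring on C7 makes C4=C7 a styrene that accepts at C4 and stabilises the C7 radical. The C3 stereocenter directs the new C4 center trans.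
- C3 ⇐ Evans alkylation of the dienolate of an N-(4-arylbut-3-enoyl)oxazolidinone with 4-benzyloxy-3-methoxybenzyl bromide.
- 4-Arylbut-3-enoic acid ⇐ Wittig reaction of 3,4,5-trimethoxybenzaldehyde with (2-carboxyethyl)triphenylphosphonium bromide.

Key step: step 8

Remark: the lactone is numbered O1, C2 (carbonyl), C3, C4, C5 (OCH2), and C7 is the benzylic carbon on C4. The target is the trans-(3R,4R) isomer. Compounds 1, 3, 4 and 7 are taken as commercial.

## Route

Step 1
Reactants: 1 4-benzyloxy-3-methoxybenzyl alcohol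
Product: 2 4-benzyloxy-3-methoxybenzyl bromide
Conditions: PBr3 (0.4 equiv), Et2O, 0 °C
Reagents that add atoms: phosphorus tribromide, BrP(Br)Br
Why: Alcohol-to-bromide substitution with PBr3 proceeds by SN2 displacement on the phosphite ester of the activated primary benzylic alcohol, and the aryl benzyl ether is untouched at 0 °C.

Step 2
Reactants: 3 3,4,5-trimethoxybenzaldehyde; 4 (2-carboxyethyl)triphenylphosphonium bromide
Product: 6 (E)-4-(3,4,5-trimethoxyphenyl)but-3-enoic acid, via phosphonium ylide carboxylate 5 (not isolated)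
Conditions: KOtBu (2.2 equiv), THF, 0 °C to rt; then 1 M HCl
Reagents that add atoms: none
Why: Wittig olefination of the aromatic aldehyde with the carboxylate-bearing ylide 5 should give mainly the E-alkene, which aryl conjugation holds in the β,γ-position, and residual Z-isomer is harmless because step 8 erases the alkene geometry.

Step 3
Reactants: 6 (E)-4-(3,4,5-trimethoxyphenyl)but-3-enoic acid; 7 (R)-4-benzyloxazolidin-2-one
Product: 9 (R)-4-benzyl-3-[(E)-4-(3,4,5-trimethoxyphenyl)but-3-enoyl]oxazolidin-2-one, via mixed pivalic anhydride 8 (not isolated)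
Conditions: PivCl, Et3N, THF, −20 °C; then LiCl, 7, −20 °C to rt
Reagents that add atoms: none
Why: N-acylation of the oxazolidinone through the mixed pivalic anhydride (Et3N/LiCl protocol) needs no strong base, so the acidic styrylacetyl CH2 is not a liability, and no stereocenter is formed.

Step 4
Reactants: 9 (R)-4-benzyl-3-[(E)-4-(3,4,5-trimethoxyphenyl)but-3-enoyl]oxazolidin-2-one; 2 4-benzyloxy-3-methoxybenzyl bromide
Product: 11 (R)-4-benzyl-3-[(2R,3E)-2-(4-benzyloxy-3-methoxybenzyl)-4-(3,4,5-trimethoxyphenyl)but-3-enoyl]oxazolidin-2-one, via sodium dienolate 10 (not isolated)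
Conditions: NaN(SiMe3)2 (1.05 equiv), THF, −78 °C; then 2, −78 to −45 °C; sat. NH4Cl at −78 °C
Reagents that add atoms: none
Why: Evans asymmetric alkylation: the chelated Z(O)-dienolate 10 should react at its α-carbon (the kinetic site of dienolates) on the face opposite the benzyl group of the (R)-auxiliary, which sets the R configuration of the future lactone C3.

Step 5
Reactants: 11 (R)-4-benzyl-3-[(2R,3E)-2-(4-benzyloxy-3-methoxybenzyl)-4-(3,4,5-trimethoxyphenyl)but-3-enoyl]oxazolidin-2-one
Product: 13 (2R,3E)-2-(4-benzyloxy-3-methoxybenzyl)-4-(3,4,5-trimethoxyphenyl)but-3-enoic acid, via lithium peroxycarboxylate 12 (not isolated)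
Conditions: LiOH, 30% H2O2, THF/H2O (3:1), 0 °C; then Na2SO3; 1 M HCl
Reagents that add atoms: hydrogen peroxide (acting as LiOOH), OO
Why: Hydroperoxide cleavage of the N-acyloxazolidinone (Evans LiOH/H2O2 conditions) attacks the exocyclic carbonyl selectively and quickly at 0 °C, which should leave the α-stereocenter and the styrene intact, and sulfite reduces percarboxylate 12 to the carboxylate.

Step 6
Reactants: 13 (2R,3E)-2-(4-benzyloxy-3-methoxybenzyl)-4-(3,4,5-trimethoxyphenyl)but-3-enoic acid
Product: 14 chloromethyl (2R,3E)-2-(4-benzyloxy-3-methoxybenzyl)-4-(3,4,5-trimethoxyphenyl)but-3-enoate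
Conditions: ClCH2OSO2Cl, NaHCO3, Bu4NHSO4 (cat.), CH2Cl2/H2O, 0 °C to rt
Reagents that add atoms: chloromethyl chlorosulfate, ClCOS(=O)(=O)Cl
Why: Phase-transfer O-alkylation of the carboxylate displaces chlorosulfate (the better leaving group) to give the chloromethyl ester, under bicarbonate buffering that is too weak to enolise the α-stereocenter.

Step 7
Reactants: 14 chloromethyl (2R,3E)-2-(4-benzyloxy-3-methoxybenzyl)-4-(3,4,5-trimethoxyphenyl)but-3-enoate
Product: 15 iodomethyl (2R,3E)-2-(4-benzyloxy-3-methoxybenzyl)-4-(3,4,5-trimethoxyphenyl)but-3-enoate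
Conditions: NaI, acetone, rt, dark; used at once
Reagents that add atoms: sodium iodide, [Na+].[I-]
Why: Finkelstein halide exchange is driven by precipitation of NaCl from acetone, and SN2 at the acyloxymethyl carbon does not touch the stereocenter.

Step 8
Reactants: 15 iodomethyl (2R,3E)-2-(4-benzyloxy-3-methoxybenzyl)-4-(3,4,5-trimethoxyphenyl)but-3-enoate
Product: 18 (3R,4R)-3-(4-benzyloxy-3-methoxybenzyl)-4-(3,4,5-trimethoxybenzyl)dihydrofuran-2(3H)-one, via acyloxymethyl radical 16 (not isolated), via benzylic radical 17 (not isolated)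
Conditions: Bu3SnH (1.3 equiv), AIBN (0.2 equiv), syringe pump over 8 h into 15 (0.005 M), degassed PhMe, 110 °C; then aq KF
Reagents that add atoms: none
Why: Bu3Sn• abstracts iodine from 15 to give acyloxymethyl radical 16, which, once the ester has rotated into its s-cis rotamer, adds through C5 to C4 of the C4=C7 styrene to give benzylic radical 17 (stabilised by the 3,4,5-trimethoxyphenyl ring), and 17 takes hydrogen from Bu3SnH to give 18 and carry the chain. The closest known reaction type is the stannane-mediated 5-exo closure of (alk-3-enoyloxy)methyl radicals from halomethyl alk-3-enoates to γ-butyrolactones; in polar terms it joins two acceptor-type carbons (the oxygen-bound C5 and C4 β to the carbonyl), which only the radical makes possible. The only ring closed is the γ-lactone, by 5-exo-trig attack, and the 6-endo mode is disfavoured because it would give a non-benzylic radical. The new stereocenter C4 is controlled by the existing C3 center: in the favoured transition state the C3–H bond eclipses the C4=C7 bond (least allylic strain), which places the C3 benzyl group trans to the C4–C7 bond and should give (3R,4R); because C7 becomes CH2, E- and Z-alkene converge on the same product. The step needs ring closure to outrun hydrogen transfer to 16, which is secured by the fast-accepting styrene, the 110 °C temperature (faster ester rotation) and the millimolar stannane concentration from slow addition; it also needs trans over cis, which rests on the C3 substituent, and any cis isomer must be removed by chromatography and not epimerised, because epimerisation at C3 would lead to the enantiomer of the target.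

Step 9
Reactants: 18 (3R,4R)-3-(4-benzyloxy-3-methoxybenzyl)-4-(3,4,5-trimethoxybenzyl)dihydrofuran-2(3H)-one
Product: 19 (3R,4R)-3-(4-hydroxy-3-methoxybenzyl)-4-(3,4,5-trimethoxybenzyl)dihydrofuran-2(3H)-one (CNP0261601.1)
Conditions: H2 (1 atm), 10% Pd/C, EtOAc, rt
Reagents that add atoms: none
Why: Catalytic hydrogenolysis of the aryl benzyl ether on Pd/C is neutral, so the lactone, the aryl methyl ethers and both stereocenters (no base, no enolisation) should be unaffected.

## Compound list

1 | 4-benzyloxy-3-methoxybenzyl alcohol | COc1cc(CO)ccc1OCc1ccccc1 | starting material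
2 | 4-benzyloxy-3-methoxybenzyl bromide | COc1cc(CBr)ccc1OCc1ccccc1 | intermediate
3 | 3,4,5-trimethoxybenzaldehyde | COc1cc(C=O)cc(OC)c1OC | starting material
4 | (2-carboxyethyl)triphenylphosphonium bromide | OC(=O)CC[P+](c1ccccc1)(c1ccccc1)c1ccccc1.[Br-] | starting material
5 | potassium 3-(triphenylphosphoranylidene)propanoate (ylide) | [K+].[O-]C(=O)CC=P(c1ccccc1)(c1ccccc1)c1ccccc1 | intermediate (not isolated)
6 | (E)-4-(3,4,5-trimethoxyphenyl)but-3-enoic acid | OC(=O)C/C=C/c1cc(OC)c(OC)c(OC)c1 | intermediate
7 | (R)-4-benzyloxazolidin-2-one | O=C1N[C@H](Cc2ccccc2)CO1 | starting material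
8 | (E)-4-(3,4,5-trimethoxyphenyl)but-3-enoic pivalic anhydride | CC(C)(C)C(=O)OC(=O)C/C=C/c1cc(OC)c(OC)c(OC)c1 | intermediate (not isolated)
9 | (R)-4-benzyl-3-[(E)-4-(3,4,5-trimethoxyphenyl)but-3-enoyl]oxazolidin-2-one | O=C(C/C=C/c1cc(OC)c(OC)c(OC)c1)N1[C@H](Cc2ccccc2)COC1=O | intermediate
10 | sodium Z(O)-dienolate of 9 | [Na+].[O-]/C(=C\C=C\c1cc(OC)c(OC)c(OC)c1)N1[C@H](Cc2ccccc2)COC1=O | intermediate (not isolated)
11 | (R)-4-benzyl-3-[(2R,3E)-2-(4-benzyloxy-3-methoxybenzyl)-4-(3,4,5-trimethoxyphenyl)but-3-enoyl]oxazolidin-2-one | COc1cc(C[C@H](/C=C/c2cc(OC)c(OC)c(OC)c2)C(=O)N2[C@H](Cc3ccccc3)COC2=O)ccc1OCc1ccccc1 | intermediate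
12 | lithium (2R,3E)-2-(4-benzyloxy-3-methoxybenzyl)-4-(3,4,5-trimethoxyphenyl)but-3-eneperoxoate | COc1cc(C[C@H](/C=C/c2cc(OC)c(OC)c(OC)c2)C(=O)O[O-])ccc1OCc1ccccc1.[Li+] | intermediate (not isolated)
13 | (2R,3E)-2-(4-benzyloxy-3-methoxybenzyl)-4-(3,4,5-trimethoxyphenyl)but-3-enoic acid | COc1cc(C[C@H](/C=C/c2cc(OC)c(OC)c(OC)c2)C(O)=O)ccc1OCc1ccccc1 | intermediate
14 | chloromethyl (2R,3E)-2-(4-benzyloxy-3-methoxybenzyl)-4-(3,4,5-trimethoxyphenyl)but-3-enoate | COc1cc(C[C@H](/C=C/c2cc(OC)c(OC)c(OC)c2)C(=O)OCCl)ccc1OCc1ccccc1 | intermediate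
15 | iodomethyl (2R,3E)-2-(4-benzyloxy-3-methoxybenzyl)-4-(3,4,5-trimethoxyphenyl)but-3-enoate | COc1cc(C[C@H](/C=C/c2cc(OC)c(OC)c(OC)c2)C(=O)OCI)ccc1OCc1ccccc1 | intermediate
16 | acyloxymethyl radical from 15 | COc1cc(C[C@H](/C=C/c2cc(OC)c(OC)c(OC)c2)C(=O)O[CH2])ccc1OCc1ccccc1 | intermediate (not isolated)
17 | cyclised C7 benzylic radical | COc1cc(C[C@H]2C(=O)OC[C@@H]2[CH]c2cc(OC)c(OC)c(OC)c2)ccc1OCc1ccccc1 | intermediate (not isolated)
18 | (3R,4R)-3-(4-benzyloxy-3-methoxybenzyl)-4-(3,4,5-trimethoxybenzyl)dihydrofuran-2(3H)-one | COc1cc(C[C@H]2C(=O)OC[C@@H]2Cc2cc(OC)c(OC)c(OC)c2)ccc1OCc1ccccc1 | intermediate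
19 | (3R,4R)-3-(4-hydroxy-3-methoxybenzyl)-4-(3,4,5-trimethoxybenzyl)dihydrofuran-2(3H)-one (CNP0261601.1) | COc1cc(C[C@H]2C(=O)OC[C@@H]2Cc2cc(OC)c(OC)c(OC)c2)ccc1O | target

## Step count and risks

Total step count: 9. Longest linear sequence: 8 steps (steps 2 to 9, from 3 and 4); step 1 is a one-step side branch.

Steps most likely to fail:

1. Step 8. Hydrogen transfer to the open-chain radical may occur before the ester reaches its reactive rotamer, and facial discrimination at C4 may be incomplete. The fallback builds the lactone first and sets C3 last; it sets out from 3 (and uses 2) and comes back at 18. Stobbe condensation of 3 with dimethyl succinate (NaOMe, MeOH, reflux) would give (E)-3-(methoxycarbonyl)-4-(3,4,5-trimethoxyphenyl)but-3-enoic acid F1. Asymmetric hydrogenation (H2, [Rh(cod)2]BF4 with a chiral bisphosphine of the DIOP family, ligand antipode chosen for the R product) would give (R)-3-(methoxycarbonyl)-4-(3,4,5-trimethoxyphenyl)butanoic acid F2. Reduction of the ester in the potassium salt with Ca(BH4)2 (from CaCl2 and NaBH4, EtOH) and acid lactonisation would give (R)-4-(3,4,5-trimethoxybenzyl)dihydrofuran-2(3H)-one F3. Enolisation with LiN(iPr)2 (THF, −78 °C) and alkylation with 2, anti to the C4 substituent, should give 18.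

2. Step 4. Alkylation may occur at the γ-carbon, or proton exchange between the product and the dienolate may erode the newly set α-stereocenter. The fallback replaces auxiliary control by resolution; it sets out from 6 and comes back at 13. The dianion of 6 (LiN(iPr)2, 2.2 equiv, THF, −78 °C) would be alkylated at the α-carbon with 2 to give racemic (E)-2-(4-benzyloxy-3-methoxybenzyl)-4-(3,4,5-trimethoxyphenyl)but-3-enoic acid F4, whose monoanionic product no longer exchanges its α-proton. Preparative chiral SFC would then deliver the R enantiomer 13.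

3. Step 7. The iodomethyl ester may hydrolyse or lose iodide during isolation and on heating. The fallback changes the radical precursor; it sets out from 14 and comes back at 18. Displacement of chloride in 14 with potassium O-ethyl xanthate (acetone, rt) would give the bench-stable S-(acyloxymethyl) O-ethyl xanthate F5. Under the slow-addition Bu3SnH/AIBN conditions (PhMe, 110 °C) F5 would release the same radical 16 by stannyl addition to the thiocarbonyl and C–S fragmentation, and so give 18.

## Further compounds

F1 | step 8 | (E)-3-(methoxycarbonyl)-4-(3,4,5-trimethoxyphenyl)but-3-enoic acid | OC(=O)C/C(C(=O)OC)=C\c1cc(OC)c(OC)c(OC)c1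
F2 | step 8 | (R)-3-(methoxycarbonyl)-4-(3,4,5-trimethoxyphenyl)butanoic acid | COC(=O)[C@H](Cc1cc(OC)c(OC)c(OC)c1)CC(O)=O
F3 | step 8 | (R)-4-(3,4,5-trimethoxybenzyl)dihydrofuran-2(3H)-one | O=C1OC[C@H](Cc2cc(OC)c(OC)c(OC)c2)C1
F4 | step 4 | racemic (E)-2-(4-benzyloxy-3-methoxybenzyl)-4-(3,4,5-trimethoxyphenyl)but-3-enoic acid | COc1cc(CC(/C=C/c2cc(OC)c(OC)c(OC)c2)C(O)=O)ccc1OCc1ccccc1
F5 | step 7 | (ethoxycarbonothioylsulfanyl)methyl (2R,3E)-2-(4-benzyloxy-3-methoxybenzyl)-4-(3,4,5-trimethoxyphenyl)but-3-enoate | COc1cc(C[C@H](/C=C/c2cc(OC)c(OC)c(OC)c2)C(=O)OCSC(=S)OCC)ccc1OCc1ccccc1
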